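**Plan**
- Retrosynthesis: the two phenolic OH groups are masked as methyl ethers. The pyranone ring is then cut at two bonds at once, O1–C8a and C4–C4a. This is the reverse of inserting the arene carbons C4a/C8a, as an aryne, into the acyl–oxygen bond of a four-membered lactone, (S)-4-heptadecyloxetan-2-one, in which O1, C2, C3 and C4 are already joined.
- Enabling feature: the strained O1–C4(=O) bond of the oxetan-2-one, and on the benzene ring the adjacent pair C4a/C8a flanked by C5–OMe and C8–Me. The C5 oxygen polarises the aryne so that O1 goes to C8a and the acyl carbon C4 to C4a.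
- Forward, arene: 2,6-dimethoxytoluene is taken to the hexasubstituted o-silylaryl triflate by meta C–H borylation/oxidation, ortho-formylation, hydrogenolysis, bromination and retro-Brook/triflation.
- Forward, heterocycle: it grows oxirane → oxetanone → pyranone (3 → 4 → 6). (S)-Epichlorohydrin and a C16 Grignard reagent give the epoxide, carbonylation gives the β-lactone, the aryne expands it by two atoms, and double O-demethylation ends the route.
- Stereochemistry: the only stereocenter, C2, comes from (S)-epichlorohydrin. No bond at this carbon is broken in any step, so it is carried through with retention.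

Key step: step 8

Remark: C2 of the target is (S) (priorities O1 > C3 > C1' of the chain > H). Compounds 1, 11 and 12 and all reagents are taken as commercial.

**Step 1**
Reactants: 1 2,6-dimethoxytoluene
Product: 3 3,5-dimethoxy-4-methylphenol, via aryl pinacol boronate 2 (not isolated)
Conditions: [Ir(OMe)(cod)]2 (cat.), dtbpy (cat.), B2pin2, THF, 80 °C; then 30% H2O2, aq. NaOH, THF, 0 °C → rt
Reagents that add atoms: bis(pinacolato)diboron, CC1(C)OB(OC1(C)C)B1OC(C)(C)C(C)(C)O1 (boron of 2 only); hydrogen peroxide, OO (oxygen of 3)
Why: Sterically governed Ir-catalysed C–H borylation (Hartwig–Miyaura type) should take the only ring C–H of 1 without an ortho substituent, meta to both methoxy groups, and oxidation of the C–B bond then gives the 1,3,5-oxygen pattern that electrophilic substitution cannot reach.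

**Step 2**
Reactants: 3 3,5-dimethoxy-4-methylphenol
Product: 4 6-hydroxy-2,4-dimethoxy-3-methylbenzaldehyde
Conditions: MgCl2, Et3N, (CH2O)n, MeCN, reflux; aq. HCl work-up
Reagents that add atoms: paraformaldehyde (as formaldehyde), C=O
Why: In the Mg-mediated ortho-formylation of phenols (Casnati–Skattebøl) the magnesium phenoxide delivers formaldehyde only ortho to OH, and the two ortho positions of 3 are equivalent, so a single salicylaldehyde should form.

**Step 3**
Reactants: 4 6-hydroxy-2,4-dimethoxy-3-methylbenzaldehyde
Product: 5 3,5-dimethoxy-2,4-dimethylphenol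
Conditions: H2 (3 atm), 10% Pd/C, AcOH, cat. HCl, rt
Reagents that add atoms: none
Why: Hydrogenolysis of an electron-rich ortho-hydroxybenzaldehyde over Pd/C in acid should pass through the benzylic alcohol to the methyl group, while the aryl methyl ethers are inert.

**Step 4**
Reactants: 5 3,5-dimethoxy-2,4-dimethylphenol
Product: 6 2-bromo-3,5-dimethoxy-4,6-dimethylphenol
Conditions: NBS (1.0 equiv), CH2Cl2, −20 → 0 °C, dark
Reagents that add atoms: N-bromosuccinimide, O=C1CCC(=O)N1Br
Why: Electrophilic aromatic bromination can only occur at the single remaining ring position, which is activated ortho to OH and ortho/para to the methoxy groups.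

**Step 5**
Reactants: 6 2-bromo-3,5-dimethoxy-4,6-dimethylphenol
Product: 10 3,5-dimethoxy-4,6-dimethyl-2-(trimethylsilyl)phenyl trifluoromethanesulfonate, via aryl trimethylsilyl ether 7 (not isolated), via aryllithium 8 (not isolated), via lithium 2-silylphenoxide 9 (not isolated)
Conditions: HMDS, THF, 70 °C, then evaporation; n-BuLi, THF, −78 °C; Tf2O, −78 °C → rt
Reagents that add atoms: hexamethyldisilazane, C[Si](C)(C)N[Si](C)(C)C; triflic anhydride, O=S(=O)(OS(=O)(=O)C(F)(F)F)C(F)(F)F; n-butyllithium, [Li]CCCC (lithium of 8 and 9 only)
Why: This is the standard assembly of an o-silylaryl triflate by O-silylation, Br–Li exchange, anionic 1,3-O→C silyl shift (retro-Brook rearrangement) and O-triflation, which places SiMe3 on the former C–Br carbon and OTf on the former phenol oxygen.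

**Step 6**
Reactants: 11 1-bromohexadecane; 12 (S)-epichlorohydrin
Product: 15 (S)-2-heptadecyloxirane, via hexadecylmagnesium bromide 13 (not isolated), via (S)-1-chlorononadecan-2-ol 14 (not isolated)
Conditions: Mg, THF, reflux; CuI (10 mol%), 12, THF, −40 → 0 °C; then NaOH, rt
Reagents that add atoms: magnesium, [Mg] (in 13 only)
Why: Copper-catalysed Grignard opening of the epoxide at its CH2 terminus and base-induced closure of the alkoxide onto CH2Cl (intramolecular Williamson reaction) move the epoxide without touching a bond of the stereocenter, so (S)-12 should give (S)-15.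

**Step 7**
Reactants: 15 (S)-2-heptadecyloxirane
Product: 16 (S)-4-heptadecyloxetan-2-one
Conditions: [(salph)Al(THF)2][Co(CO)4] (2 mol%), CO (60 bar), DME, 50 °C
Reagents that add atoms: carbon monoxide, [C-]#[O+]
Why: In the ring-expanding carbonylation of epoxides by a Lewis acid/cobaltate ion pair, the cobaltate opens the activated epoxide at the unsubstituted carbon, CO inserts and the alkoxide closes onto the acyl cobalt, so CO enters the CH2–O bond and the C–O bond of the stereocenter is retained, giving the (S)-β-lactone.

**Step 8**
Reactants: 10 3,5-dimethoxy-4,6-dimethyl-2-(trimethylsilyl)phenyl trifluoromethanesulfonate; 16 (S)-4-heptadecyloxetan-2-one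
Product: 19 (S)-2-heptadecyl-5,7-dimethoxy-6,8-dimethylchroman-4-one, via 3,5-dimethoxy-4,6-dimethylbenzyne 17 (not isolated), via aryl anion acyloxonium zwitterion 18 (not isolated)
Conditions: TBAT (1.5 equiv), 16 (2 equiv), toluene, 50 °C; 10 added slowly by syringe pump
Reagents that add atoms: none
Why: Proposed new method: fluoride should convert 10 into aryne 17, whose carbon remote from the C–OMe carbon (the one next to C–Me) is attacked by the ring oxygen of the strained lactone 16; the aryl anion of zwitterion 18, held ortho to the O-aryl acyloxonium, then adds to the acyl carbon and the acyl–O bond breaks, so the two arene carbons are inserted into the O–C(=O) bond. The closest known reaction types are the σ-insertion of arynes into the N–C(=O) bond of amides and β-lactams (giving 2,3-dihydroquinolin-4-ones) and the C–O addition of carboxylic acids across arynes to give o-hydroxyaryl ketones; the insertion into the acyl–O bond of a lactone is the untested part, and ring strain and the ether-like, weakly conjugated ring oxygen make a β-lactone the ester most likely to do it. The six-membered ring closes by 4-exo-trig attack of the aryl carbanion on the acyl carbon followed by scission of the endocyclic acyl–O bond of the former lactone, a net 4 → 6 ring expansion by two atoms. No stereocenter is formed: C2 is carried over from 16 and none of its bonds is broken, so the (S) configuration should be kept. The step needs regioselectivity in the aryne addition, which the inductively polarising C5 methoxy group should secure as in 3-alkoxybenzynes (O to the distal carbon C8a, acyl to C4a), and chemoselectivity for acyl–O over alkyl–O cleavage, which follows from delivery of the carbanion to the carbonyl carbon through the only accessible four-membered transition state. Non-basic TBAT, excess lactone and slow addition of 10 are meant to limit lactone oligomerisation and aryne self-reaction.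

**Step 9**
Reactants: 19 (S)-2-heptadecyl-5,7-dimethoxy-6,8-dimethylchroman-4-one
Product: 20 (S)-2-heptadecyl-5,7-dihydroxy-6,8-dimethylchroman-4-one
Conditions: BBr3 (5 equiv), CH2Cl2, −78 → 0 °C; then ice-water
Reagents that add atoms: none
Why: BBr3 cleavage of aryl methyl ethers should remove the 5-methyl ether through chelation with C4=O and the 7-methyl ether as a twisted di-ortho-substituted anisole, while the ring oxygen is a poorly basic vinylogous ester oxygen and C2 lies β to the carbonyl, so the C2–O bond and the (S) centre should survive.

**Compound list**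
1 | 2,6-dimethoxytoluene | COc1cccc(OC)c1C | starting material
2 | 2-(3,5-dimethoxy-4-methylphenyl)-4,4,5,5-tetramethyl-1,3,2-dioxaborolane | COc1cc(B2OC(C)(C)C(C)(C)O2)cc(OC)c1C | intermediate
3 | 3,5-dimethoxy-4-methylphenol | COc1cc(O)cc(OC)c1C | intermediate
4 | 6-hydroxy-2,4-dimethoxy-3-methylbenzaldehyde | O=Cc1c(O)cc(OC)c(C)c1OC | intermediate
5 | 3,5-dimethoxy-2,4-dimethylphenol | Oc1cc(OC)c(C)c(OC)c1C | intermediate
6 | 2-bromo-3,5-dimethoxy-4,6-dimethylphenol | Oc1c(Br)c(OC)c(C)c(OC)c1C | intermediate
7 | (2-bromo-3,5-dimethoxy-4,6-dimethylphenoxy)trimethylsilane | C[Si](C)(C)Oc1c(Br)c(OC)c(C)c(OC)c1C | intermediate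
8 | [2,4-dimethoxy-3,5-dimethyl-6-(trimethylsilyloxy)phenyl]lithium | [Li]c1c(O[Si](C)(C)C)c(C)c(OC)c(C)c1OC | intermediate
9 | lithium 3,5-dimethoxy-4,6-dimethyl-2-(trimethylsilyl)phenolate | [Li+].[O-]c1c(C)c(OC)c(C)c(OC)c1[Si](C)(C)C | intermediate
10 | 3,5-dimethoxy-4,6-dimethyl-2-(trimethylsilyl)phenyl trifluoromethanesulfonate | C[Si](C)(C)c1c(OC)c(C)c(OC)c(C)c1OS(=O)(=O)C(F)(F)F | intermediate
11 | 1-bromohexadecane | CCCCCCCCCCCCCCCCBr | starting material
12 | (S)-epichlorohydrin, (S)-2-(chloromethyl)oxirane | ClC[C@@H]1CO1 | starting material
13 | hexadecylmagnesium bromide | CCCCCCCCCCCCCCCC[Mg]Br | intermediate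
14 | (S)-1-chlorononadecan-2-ol | ClC[C@@H](O)CCCCCCCCCCCCCCCCC | intermediate
15 | (S)-2-heptadecyloxirane | CCCCCCCCCCCCCCCCC[C@H]1CO1 | intermediate
16 | (S)-4-heptadecyloxetan-2-one | CCCCCCCCCCCCCCCCC[C@H]1CC(=O)O1 | intermediate
17 | 3,5-dimethoxy-4,6-dimethylbenzyne | COC1=C(C)C(OC)=C(C)C#C1 | intermediate
18 | 2-[(4S)-4-heptadecyl-2-oxooxetan-1-ium-1-yl]-4,6-dimethoxy-3,5-dimethylbenzen-1-ide | CCCCCCCCCCCCCCCCC[C@H]1CC(=O)[O+]1c1c(C)c(OC)c(C)c(OC)[c-]1 | intermediate
19 | (S)-2-heptadecyl-5,7-dimethoxy-6,8-dimethylchroman-4-one | CCCCCCCCCCCCCCCCC[C@H]1CC(=O)c2c(OC)c(C)c(OC)c(C)c2O1 | intermediate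
20 | (S)-2-heptadecyl-5,7-dihydroxy-6,8-dimethylchroman-4-one | CCCCCCCCCCCCCCCCC[C@H]1CC(=O)c2c(O)c(C)c(O)c(C)c2O1 | target

**Step count and risks**
Total steps: 9. Longest linear sequence: 7 (steps 1–5, 8, 9).

Step 8 (ring expansion). The neutral lactone oxygen may add too slowly to the electron-rich aryne, so that the aryne is lost to self-reaction or solvent. The lactone may be oligomerised by fluoride. Attack through the carbonyl oxygen, followed by proton transfer and ring-opening to an achiral enone that re-closes, would erode the enantiopurity. The fallback uses known chemistry and gives up the ring expansion. It sets out from phenol 5. Friedel–Crafts C-acetylation at its only free ring position (Ac2O, BF3·OEt2, 80 °C) should give 1-(2-hydroxy-4,6-dimethoxy-3,5-dimethylphenyl)ethan-1-one F1. Condensation with DMF dimethyl acetal (toluene, 100 °C) should give the enaminone (E)-3-(dimethylamino)-1-(2-hydroxy-4,6-dimethoxy-3,5-dimethylphenyl)prop-2-en-1-one F2, which closes with aqueous HCl to 5,7-dimethoxy-6,8-dimethyl-4H-chromen-4-one F3. Copper-catalysed asymmetric conjugate addition of heptadecylmagnesium bromide (CuBr·SMe2, a Josiphos-type ferrocenyl diphosphine in the enantiomeric form that gives the (S)-adduct, t-BuOMe/CH2Cl2, −78 °C) comes back to the route at 19.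

Step 9 (double demethylation). BBr3 may open the pyranone ring at O1–C2 by a Lewis-acid-promoted retro-oxa-Michael process and let it re-close with loss of configuration, or the cleavage may stop at a mono-ether. The fallback sets out from 19 and removes the two ethers one at a time by different mechanisms. BCl3 (1.1 equiv, CH2Cl2, −78 → 0 °C) should cleave only the chelated peri ether to give (S)-2-heptadecyl-5-hydroxy-7-methoxy-6,8-dimethylchroman-4-one F4. The remaining 7-methyl ether, para to the carbonyl, is then cleaved without Lewis acid by SN2 demethylation with sodium ethanethiolate (DMF, 120 °C). The 5-phenoxide, formed first, deactivates the ketone towards enolisation. Acidification comes back to the route at 20.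

Step 5 (silyl triflate). On the hexasubstituted ring the O→C silyl shift or the triflation of the doubly ortho-substituted phenoxide may be slow, so that protonation of the aryllithium or loss of silicon takes over. The fallback sets out from phenol 5 and bypasses 6. Isopropyl isocyanate with catalytic Et3N (CH2Cl2, rt) should give 3,5-dimethoxy-2,4-dimethylphenyl N-isopropylcarbamate F5. In-situ N-silylation (TBSOTf, TMEDA, Et2O), ortho-lithiation at the only ring C–H, which lies between the carbamate and a methoxy group (n-BuLi, −78 °C), and a TMSCl quench should give 3,5-dimethoxy-4,6-dimethyl-2-(trimethylsilyl)phenyl N-isopropylcarbamate F6. Carbamate cleavage (DBU, Et2NH, MeCN, 40 °C) and triflation of the phenoxide in the same flask (PhNTf2) come back to the route at 10.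

**Further compounds**
F1 | step 8 | 1-(2-hydroxy-4,6-dimethoxy-3,5-dimethylphenyl)ethan-1-one | CC(=O)c1c(O)c(C)c(OC)c(C)c1OC
F2 | step 8 | (E)-3-(dimethylamino)-1-(2-hydroxy-4,6-dimethoxy-3,5-dimethylphenyl)prop-2-en-1-one | CN(C)/C=C/C(=O)c1c(O)c(C)c(OC)c(C)c1OC
F3 | step 8 | 5,7-dimethoxy-6,8-dimethyl-4H-chromen-4-one | COc1c(C)c(OC)c2c(=O)ccoc2c1C
F4 | step 9 | (S)-2-heptadecyl-5-hydroxy-7-methoxy-6,8-dimethylchroman-4-one | CCCCCCCCCCCCCCCCC[C@H]1CC(=O)c2c(O)c(C)c(OC)c(C)c2O1
F5 | step 5 | 3,5-dimethoxy-2,4-dimethylphenyl N-isopropylcarbamate | CC(C)NC(=O)Oc1cc(OC)c(C)c(OC)c1C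
F6 | step 5 | 3,5-dimethoxy-4,6-dimethyl-2-(trimethylsilyl)phenyl N-isopropylcarbamate | CC(C)NC(=O)Oc1c(C)c(OC)c(C)c(OC)c1[Si](C)(C)C
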